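**Retrosynthetic overview**

1. Vitrofolal B ⇐ its 3‑O‑methyl, 6‑O‑isopropyl ether by one BCl3 dealkylation; the target has no stereocentre to set.
2. Ring B (the ring carrying aryl, OH and CHO) is built last on the vanillin‑derived ring A. The C3–C4 bond comes from addition of a symmetric 1,3‑dimethoxyallyl anion (a homoenolate equivalent of a β‑oxygenated propanal) to a diaryl ketone. The C1–C2 ring closure (enol ether onto the unmasked aldehyde carbon) and aromatisation follow in the same flask.
3. The keto aldehyde ⇐ O‑isopropylvanillin + veratric Weinreb amide by amino‑alkoxide‑directed ortho‑lithiation (C4–C4a bond).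
4. The allyl anion ⇐ 1,3‑dimethoxypropene ⇐ 1,1,3‑trimethoxypropane. Ring A and the pendant veratryl ring are bought; only ring B is formed.

Assumption: the target has no stereocentre, and the pendant aryl ring has two ortho hydrogens, so the biaryl axis is not stereogenic; the compound is achiral and "single enantiomer" is met without an asymmetric step.

Locants C1–C8a below are those of the naphthalene‑2‑carbaldehyde core of 11 and 12 (C2 carries CHO, C3 the oxygen, C4 the aryl group, C5 OMe, C6 the second oxygen).

**Route**

Step 1
Reactants: 1 1,1,3-trimethoxypropane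
Product: 2 1,3-dimethoxyprop-1-ene (E/Z mixture)
Conditions: TMSOTf (1.1 equiv), i-Pr2NEt (1.3 equiv), CH2Cl2, −20 → 23 °C; aq. NaHCO3; distil
Reagents that add atoms: none
Why: Acetal-to-enol-ether elimination: the silyl triflate ionises the acetal to an oxocarbenium ion and the hindered amine removes the α‑proton, and these aprotic kinetic conditions avoid the acid‑mediated allylic scrambling to acrolein dimethyl acetal.

Step 2
Reactants: 3 3-methoxy-4-(propan-2-yloxy)benzaldehyde (O‑isopropylvanillin); 4 N,3,4-trimethoxy-N-methylbenzamide
Product: 7 2-(3,4-dimethoxybenzoyl)-3-methoxy-4-(propan-2-yloxy)benzaldehyde, via lithium amino alkoxide 5 (not isolated), via ortho-lithiated amino alkoxide 6 (not isolated)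
Conditions: LiN(Me)CH2CH2NMe2 (1.1 equiv, from Me(H)NCH2CH2NMe2 + n-BuLi), THF, −20 °C; n-BuLi (2.5 equiv), −20 °C, 20 h; 4 (3 equiv), −78 → 23 °C; 2 M HCl
Reagents that add atoms: none
Why: Directed ortho‑metalation (Comins amino alkoxide) followed by Weinreb ketone synthesis: the in‑situ amino alkoxide and the 3‑methoxy group together direct lithiation to the carbon between them, as is known for veratraldehyde, and the chelated tetrahedral adduct of the Weinreb amide stops at the ketone stage until acid work‑up releases both carbonyl groups.

Step 3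
Reactants: 7 2-(3,4-dimethoxybenzoyl)-3-methoxy-4-(propan-2-yloxy)benzaldehyde; 2 1,3-dimethoxyprop-1-ene
Product: 11 4-(3,4-dimethoxyphenyl)-3,5-dimethoxy-6-(propan-2-yloxy)naphthalene-2-carbaldehyde, via 1,3-dimethoxyallyllithium 8 (not isolated), via ketone-bearing amino alkoxide 9 (not isolated), via dilithium carbinolate 10 (not isolated)
Conditions: (a) 2 (2.0 equiv), s-BuLi (1.9 equiv), THF, −78 °C, 30 min; (b) 7, LiN(Me)CH2CH2NMe2 (1.1 equiv), THF, −40 °C, 20 min; (c) add (a) to (b), −78 → −40 °C; (d) AcOH (10 equiv), −78 → 23 °C; then 2 M HCl, 40 °C, 1 h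
Reagents that add atoms: water (O)
Why: Proposed new method: the symmetric allyl anion 8 is a homoenolate equivalent (the β‑carbanion of 3‑methoxypropanal; closest known reactions are carbonyl additions of lithiated allyl ethers and of 1,3‑bis(methylthio)allyllithium, combined with in‑situ amino‑alkoxide protection of an aldehyde), and because its two termini are identical no α/γ ambiguity can arise; with the aldehyde of 7 masked as 9 it can only add to the non‑enolisable diaryl ketone, joining the two formerly electrophilic carbons C4 and C3; acetic acid then turns the amino alkoxide into an iminium or oxocarbenium ion at C1 that is captured by the enol ether carbon C2 (Mannich/Prins‑type six‑ring closure), and aqueous HCl hydrolyses the resulting oxocarbenium ion to the formyl group, expels the C1 heteroatom by β‑elimination and dehydrates the doubly benzylic carbinol, with aromatisation as the driving force; both new stereocentres are destroyed, so none needs control.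

Step 4
Reactants: 11 4-(3,4-dimethoxyphenyl)-3,5-dimethoxy-6-(propan-2-yloxy)naphthalene-2-carbaldehyde
Product: 12 vitrofolal B, 4-(3,4-dimethoxyphenyl)-3,6-dihydroxy-5-methoxynaphthalene-2-carbaldehyde
Conditions: BCl3 (5 equiv), CH2Cl2, −78 → 0 °C; H2O
Reagents that add atoms: none
Why: Chemoselective Lewis‑acid ether cleavage: BCl3 removes aryl isopropyl ethers (secondary alkyl C–O) and methyl ethers ortho to a carbonyl group (six‑membered boron chelate) much faster than unactivated aryl methyl ethers, so the C5 and the two veratryl methoxy groups remain.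

**Compound list**

1 | 1,1,3-trimethoxypropane | COCCC(OC)OC | starting material
2 | 1,3-dimethoxyprop-1-ene (E/Z mixture) | COC=CCOC | intermediate
3 | 3-methoxy-4-(propan-2-yloxy)benzaldehyde | COc1cc(C=O)ccc1OC(C)C | starting material
4 | N,3,4-trimethoxy-N-methylbenzamide | CON(C)C(=O)c1ccc(OC)c(OC)c1 | starting material
5 | lithium {[2-(dimethylamino)ethyl](methyl)amino}[3-methoxy-4-(propan-2-yloxy)phenyl]methanolate (racemic, formed in the flask) | [Li+].[O-]C(N(C)CCN(C)C)c1ccc(OC(C)C)c(OC)c1 | intermediate
6 | 2-lithio derivative of 5, lithium at the ring carbon between the amino alkoxide carbon and the methoxy group (racemic, formed in the flask) | [Li+].[O-]C(N(C)CCN(C)C)c1ccc(OC(C)C)c(OC)c1[Li] | intermediate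
7 | 2-(3,4-dimethoxybenzoyl)-3-methoxy-4-(propan-2-yloxy)benzaldehyde | O=Cc1ccc(OC(C)C)c(OC)c1C(=O)c1ccc(OC)c(OC)c1 | intermediate
8 | 1,3-dimethoxyallyllithium (symmetric delocalised allyl anion, formed in the flask) | [Li]C(OC)C=COC | intermediate
9 | lithium amino alkoxide of 7, aldehyde masked by LiN(Me)CH2CH2NMe2, ketone free (racemic, formed in the flask) | [Li+].[O-]C(N(C)CCN(C)C)c1ccc(OC(C)C)c(OC)c1C(=O)c1ccc(OC)c(OC)c1 | intermediate
10 | dilithium salt of the adduct of 8 to the ketone of 9: tertiary diaryl carbinolate bearing a 1,3-dimethoxyprop-2-enyl group, aldehyde still masked (mixture of stereoisomers, formed in the flask) | [Li+].[Li+].[O-]C(N(C)CCN(C)C)c1ccc(OC(C)C)c(OC)c1C([O-])(c1ccc(OC)c(OC)c1)C(OC)C=COC | intermediate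
11 | 4-(3,4-dimethoxyphenyl)-3,5-dimethoxy-6-(propan-2-yloxy)naphthalene-2-carbaldehyde | COc1ccc(-c2c(OC)c(C=O)cc3ccc(OC(C)C)c(OC)c23)cc1OC | intermediate
12 | vitrofolal B, 4-(3,4-dimethoxyphenyl)-3,6-dihydroxy-5-methoxynaphthalene-2-carbaldehyde (achiral) | COc1ccc(-c2c(O)c(C=O)cc3ccc(O)c(OC)c23)cc1OC | target

**Step count and risks**

Total steps: 4. Longest linear sequence: 3 steps (3 → 7 → 11 → 12; the branch 1 → 2 joins at step 3).

Steps most likely to fail:

1. Step 3. The anion 8 is unprecedented as such. The ketone of 9 is di‑ortho‑substituted and may sit partly as a cyclic lactolate. In the acid stage, loss of the C3 methoxy group or Friedel–Crafts closure onto the veratryl ring could compete. Fallback: reverse the order of the two bond formations. Set out from Weinreb amide 4 and acylate 8 with it (THF, −78 °C) to give 1-(3,4-dimethoxyphenyl)-2,4-dimethoxybut-3-en-1-one F1. Then add aryllithium 6 (made from 3 as in step 2, transmetalated with CeCl3 to suppress enolisation, F1 in excess) to F1. This gives carbinolate 10 as its mixed metal alkoxide, and the route continues with the acid treatment of step 3 to 11.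

2. Step 2. The hindered aryllithium 6 may acylate slowly, and excess n-BuLi competes for 4. Fallback: change to cross‑coupling. Set out from 3, form 6 as before and quench with I2 to give 2-iodo-3-methoxy-4-(propan-2-yloxy)benzaldehyde F2. Then run a carbonylative Suzuki–Miyaura coupling with 3,4-dimethoxyphenylboronic acid (PdCl2(dppf), CO 1 atm, K2CO3, anisole, 90 °C), which comes back to the route at 7.

3. Step 4. The boron aryloxide formed at C6 could assist cleavage of the neighbouring C5 methoxy group, or the hindered C3 methoxy group could react incompletely. Fallback: separate the two cleavages by mechanism. Set out from 11 and treat with LiCl in DMF at 140 °C (SN2 at the methyl of the one methoxy group activated by the ortho formyl group) to give 4-(3,4-dimethoxyphenyl)-3-hydroxy-5-methoxy-6-(propan-2-yloxy)naphthalene-2-carbaldehyde F3. Then remove the isopropyl group alone with AlCl3 (CH2Cl2, 0 °C), which comes back to the route at 12.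

**Further compounds**

F1 | step 3 | 1-(3,4-dimethoxyphenyl)-2,4-dimethoxybut-3-en-1-one (racemic, E/Z mixture) | COC=CC(OC)C(=O)c1ccc(OC)c(OC)c1
F2 | step 2 | 2-iodo-3-methoxy-4-(propan-2-yloxy)benzaldehyde | O=Cc1ccc(OC(C)C)c(OC)c1I
F3 | step 4 | 4-(3,4-dimethoxyphenyl)-3-hydroxy-5-methoxy-6-(propan-2-yloxy)naphthalene-2-carbaldehyde | COc1ccc(-c2c(O)c(C=O)cc3ccc(OC(C)C)c(OC)c23)cc1OC
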